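**Retrosynthetic overview**
1. Target ⇒ methanol + a racemic γ-hydroxybutenolide (5-hydroxy-4-aryl-3-benzylfuran-2(5H)-one). The last step forms the ester C–O bond and, through two catalyst-controlled protonations, both stereocenters (carbene-catalysed redox ring-opening esterification).
2. Hydroxybutenolide ⇒ 3-bromo-4-aryl-5-hydroxybutenolide + prenylated benzylic pinacol boronate (sp2–sp3 Suzuki coupling at C3).
3. Bromo-butenolide ⇒ mucobromic acid + (4-hydroxyphenyl)boronic acid (site-selective Suzuki coupling at C4).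
4. Benzylic boronate ⇒ 4-hydroxy-3-prenylbenzaldehyde (tosylhydrazone reductive borylation) ⇒ 4-hydroxybenzaldehyde + prenyl bromide.
5. Rings: none is built. The only non-aromatic ring (the butenolide) is bought with mucobromic acid and opened in the last step; no protecting groups are used.

Assumption: the enantiomer of the aminoindanol-derived triazolium salt is taken to be the one that delivers the (2R,3S) product; both are equally available, and the first run shows which is needed.

**Route**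

Step 1
Reactants: 1 4-hydroxybenzaldehyde; 2 prenyl bromide (1-bromo-3-methylbut-2-ene)
Product: 3 4-hydroxy-3-(3-methylbut-2-en-1-yl)benzaldehyde
Conditions: KOH (1.1 equiv), H2O, rt, 24 h; chromatography to remove the O-prenyl ether
Reagents that add atoms: none
Why: Ortho C-alkylation of an ambident phenoxide (phenolate C-prenylation): in water the oxygen is tied up by hydrogen bonding, so the soft allylic bromide attacks the ring carbon, and with the para position blocked the only site is ortho to OH; the yield is modest and no stereocenter is formed.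

Step 2
Reactants: 3 4-hydroxy-3-(3-methylbut-2-en-1-yl)benzaldehyde; 4 4-methylbenzenesulfonohydrazide
Product: 8 2-(3-methylbut-2-en-1-yl)-4-[(4,4,5,5-tetramethyl-1,3,2-dioxaborolan-2-yl)methyl]phenol, via tosylhydrazone 5 (not isolated), via aryldiazomethane 6 (not isolated), via geminal bis-boronate 7 (not isolated)
Conditions: TsNHNH2, MeOH, rt; concentrate; then B2pin2 (1.5 equiv), NaOMe (2.2 equiv), toluene/1,4-dioxane, 110 °C; aq. NH4Cl work-up
Reagents that add atoms: bis(pinacolato)diboron, CC1(C)OB(OC1(C)C)B1OC(C)(C)C(C)(C)O1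
Why: Bamford–Stevens decomposition of the tosylhydrazone salt gives the aryldiazomethane, which inserts into the B–B bond (1,2-boryl shift with loss of N2), and methoxide/methanol mono-protodeboronates the geminal bis-boronate (reductive borylation of N-tosylhydrazones); the second equivalent of base only parks the phenol as its phenoxide and no stereocenter is formed.

Step 3
Reactants: 9 mucobromic acid (3,4-dibromo-5-hydroxyfuran-2(5H)-one); 10 (4-hydroxyphenyl)boronic acid
Product: 11 3-bromo-5-hydroxy-4-(4-hydroxyphenyl)furan-2(5H)-one (racemic)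
Conditions: PdCl2(PPh3)2 (5 mol%), CsF (3 equiv), BnEt3NCl (5 mol%), toluene/H2O (1:1), rt
Reagents that add atoms: none
Why: Site-selective Suzuki–Miyaura coupling: oxidative addition is faster at the C4–Br bond, which is beta to the lactone carbonyl (a vinylogous acyl bromide), and the fluoride/phase-transfer conditions spare the base-labile pseudo-acid; the lactol carbon stays racemic, which does not matter because it becomes the ester carbonyl.

Step 4
Reactants: 11 3-bromo-5-hydroxy-4-(4-hydroxyphenyl)furan-2(5H)-one; 8 2-(3-methylbut-2-en-1-yl)-4-[(4,4,5,5-tetramethyl-1,3,2-dioxaborolan-2-yl)methyl]phenol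
Product: 12 5-hydroxy-4-(4-hydroxyphenyl)-3-{[4-hydroxy-3-(3-methylbut-2-en-1-yl)phenyl]methyl}furan-2(5H)-one (racemic)
Conditions: Pd(OAc)2 (5 mol%), 2-dicyclohexylphosphino-2',6'-dimethoxybiphenyl (SPhos, 10 mol%), CsF (3 equiv), 1,4-dioxane/H2O (10:1), 70 °C; aq. citric acid work-up
Reagents that add atoms: none
Why: sp2–sp3 Suzuki–Miyaura coupling of the remaining alpha C–Br bond with a primary benzylic boronate that has no beta-hydrogen; the bulky electron-rich biarylphosphine drives oxidative addition at the hindered position, the free phenols and the lactol are tolerated under fluoride activation, and no new stereocenter is formed.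

Step 5
Reactants: 12 5-hydroxy-4-(4-hydroxyphenyl)-3-{[4-hydroxy-3-(3-methylbut-2-en-1-yl)phenyl]methyl}furan-2(5H)-one
Product: 14 (2R,3S)-2-{[4-hydroxy-3-(3-methylbut-2-en-1-yl)phenyl]methyl}-3-(4-hydroxyphenyl)-4-methoxy-4-oxobutanoic acid (Asperteretal G1), via ring-opened formyl acrylic acid 13 (not isolated)
Conditions: the appropriate enantiomer of cis-5a,10b-dihydro-2-(2,4,6-trimethylphenyl)-4H,6H-indeno[2,1-b][1,2,4]triazolo[4,3-d][1,4]oxazinium chloride (20 mol%), iPr2NEt (1.2 equiv), dry MeOH (20 equiv), THF, 0 °C, Ar; cold aq. citric acid work-up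
Reagents that add atoms: methanol, CO
Why: Proposed new method: the amine opens pseudo-acid 12 to the (Z)-formyl acrylate 13, the chiral triazolylidene adds to the aldehyde to give a Breslow intermediate whose homoenolate carbon (the one carrying benzyl and carboxylate) is protonated on the face left open by the indane wall (sets C2 as R), the resulting azolium enolate is then C-protonated directly beside the chiral azolium (sets C3 as S), and the acyl azolium is captured by methanol in the C–O bond-forming turnover step, so the methoxy group can only end up on the former aldehyde carbon while the spectator carboxylate becomes the free acid; the closest known reaction types are the carbene-catalysed internal redox esterification of enals, the enantioselective beta-protonation of beta,beta-disubstituted enals and the generation of azolium enolates from 4-oxo-enoates, none of which has been run on a gamma-hydroxybutenolide or used to set two adjacent stereocenters by two successive protonations.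

**Compound list**
1 | 4-hydroxybenzaldehyde | O=Cc1ccc(O)cc1 | starting material
2 | prenyl bromide (1-bromo-3-methylbut-2-ene) | CC(C)=CCBr | starting material
3 | 4-hydroxy-3-(3-methylbut-2-en-1-yl)benzaldehyde | CC(C)=CCc1cc(C=O)ccc1O | intermediate
4 | 4-methylbenzenesulfonohydrazide | Cc1ccc(cc1)S(=O)(=O)NN | starting material
5 | N'-[(E)-[4-hydroxy-3-(3-methylbut-2-en-1-yl)phenyl]methylidene]-4-methylbenzenesulfonohydrazide | CC(C)=CCc1cc(/C=N/NS(=O)(=O)c2ccc(C)cc2)ccc1O | intermediate
6 | 4-(diazomethyl)-2-(3-methylbut-2-en-1-yl)phenol (present as its sodium phenoxide) | CC(C)=CCc1cc(C=[N+]=[N-])ccc1O | intermediate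
7 | 4-[bis(4,4,5,5-tetramethyl-1,3,2-dioxaborolan-2-yl)methyl]-2-(3-methylbut-2-en-1-yl)phenol | CC(C)=CCc1cc(C(B2OC(C)(C)C(C)(C)O2)B2OC(C)(C)C(C)(C)O2)ccc1O | intermediate
8 | 2-(3-methylbut-2-en-1-yl)-4-[(4,4,5,5-tetramethyl-1,3,2-dioxaborolan-2-yl)methyl]phenol | CC(C)=CCc1cc(CB2OC(C)(C)C(C)(C)O2)ccc1O | intermediate
9 | mucobromic acid (3,4-dibromo-5-hydroxyfuran-2(5H)-one, racemic lactol) | O=C1OC(O)C(Br)=C1Br | starting material
10 | (4-hydroxyphenyl)boronic acid | OB(O)c1ccc(O)cc1 | starting material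
11 | 3-bromo-5-hydroxy-4-(4-hydroxyphenyl)furan-2(5H)-one (racemic) | O=C1OC(O)C(c2ccc(O)cc2)=C1Br | intermediate
12 | 5-hydroxy-4-(4-hydroxyphenyl)-3-{[4-hydroxy-3-(3-methylbut-2-en-1-yl)phenyl]methyl}furan-2(5H)-one (racemic) | O=C1OC(O)C(c2ccc(O)cc2)=C1Cc1ccc(O)c(CC=C(C)C)c1 | intermediate
13 | (2Z)-2-{[4-hydroxy-3-(3-methylbut-2-en-1-yl)phenyl]methyl}-3-(4-hydroxyphenyl)-4-oxobut-2-enoic acid (present as its ammonium carboxylate) | O=C/C(c1ccc(O)cc1)=C(C(=O)O)/Cc1ccc(O)c(CC=C(C)C)c1 | intermediate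
14 | (2R,3S)-2-{[4-hydroxy-3-(3-methylbut-2-en-1-yl)phenyl]methyl}-3-(4-hydroxyphenyl)-4-methoxy-4-oxobutanoic acid (Asperteretal G1) | COC(=O)[C@H](c1ccc(O)cc1)[C@@H](Cc1ccc(O)c(CC=C(C)C)c1)C(=O)O | target

**Count**
Total steps: 5. Longest linear sequence: 4 (steps 1, 2, 4, 5; step 3 is a one-step side branch).

**Steps most likely to fail, with fallbacks**

Step 2. The free phenol may interfere: the phenoxide-substituted diazo compound could give azine, or the disodium salt could be too insoluble. The fallback forms the C–B bond by Miyaura borylation of a benzylic chloride instead of carbene insertion; it sets out from 3 and comes back at 8. Compound 3 is silylated (TBSCl, imidazole, DMF) to 4-[(tert-butyldimethylsilyl)oxy]-3-(3-methylbut-2-en-1-yl)benzaldehyde F1. Reduction (NaBH4, MeOH, 0 °C) gives {4-[(tert-butyldimethylsilyl)oxy]-3-(3-methylbut-2-en-1-yl)phenyl}methanol F2. MsCl, Et3N and LiCl in CH2Cl2/THF convert it into tert-butyl[4-(chloromethyl)-2-(3-methylbut-2-en-1-yl)phenoxy]dimethylsilane F3. Borylation (B2pin2, Pd(dba)2, P(4-MeOC6H4)3, KOAc, toluene, 50 °C) gives tert-butyldimethyl{2-(3-methylbut-2-en-1-yl)-4-[(4,4,5,5-tetramethyl-1,3,2-dioxaborolan-2-yl)methyl]phenoxy}silane F4. Desilylation with Bu4NF/AcOH (THF, 0 °C) returns 8.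

Step 4. The benzylic boronate may transmetalate slowly, and the ring-opened bromo-lactol may decompose in warm aqueous fluoride. The fallback avoids the benzylic cross-coupling by building the C3–benzyl bond through reductive alkylation and the C4–aryl bond afterwards; it sets out from 3 (with 10) and comes back at 12. Tetronic acid, 3 and diethyl 2,6-dimethyl-1,4-dihydropyridine-3,5-dicarboxylate with L-proline (10 mol%) in CH2Cl2 at rt give 4-hydroxy-3-{[4-hydroxy-3-(3-methylbut-2-en-1-yl)phenyl]methyl}furan-2(5H)-one F5. The far more acidic enol is sulfonylated selectively (TsCl, 1.05 equiv iPr2NEt, CH2Cl2, 0 °C) to 4-{[4-hydroxy-3-(3-methylbut-2-en-1-yl)phenyl]methyl}-5-oxo-2,5-dihydrofuran-3-yl 4-methylbenzenesulfonate F6. Suzuki–Miyaura coupling with 10 (PdCl2(PPh3)2, KF, THF/H2O, 60 °C) gives 4-(4-hydroxyphenyl)-3-{[4-hydroxy-3-(3-methylbut-2-en-1-yl)phenyl]methyl}furan-2(5H)-one F7. Its dienolate is oxygenated at the gamma carbon (O2, DBU, MeCN, 0 °C) to 5-hydroperoxy-4-(4-hydroxyphenyl)-3-{[4-hydroxy-3-(3-methylbut-2-en-1-yl)phenyl]methyl}furan-2(5H)-one F8, which is reduced in the same flask with Me2S to lactol 12. The oxygenation must be stopped before over-oxidation to the maleic anhydride.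

Step 5 (the proposed new step). Three failure modes are plausible:
- low ee at the remote benzyl-bearing carbon;
- a syn/anti mixture;
- loss of regiocontrol if the acyl azolium is trapped by the neighbouring carboxylate as the cyclic anhydride before methanol reacts.

The fallback uses known auxiliary chemistry, sets out from 3 and comes back at 14. Compound 3 is silylated to F1 as in the fallback for step 2. Masamune–Roush olefination of F1 with commercial (4S)-4-benzyl-3-[(diethoxyphosphoryl)acetyl]-1,3-oxazolidin-2-one (LiCl, iPr2NEt, MeCN) gives (4S)-4-benzyl-3-[(2E)-3-{4-[(tert-butyldimethylsilyl)oxy]-3-(3-methylbut-2-en-1-yl)phenyl}prop-2-enoyl]-1,3-oxazolidin-2-one F9. Conjugate reduction with LiBH(sec-Bu)3 (THF, −78 °C) gives (4S)-4-benzyl-3-(3-{4-[(tert-butyldimethylsilyl)oxy]-3-(3-methylbut-2-en-1-yl)phenyl}propanoyl)-1,3-oxazolidin-2-one F10. Separately, commercial methyl (4-hydroxyphenyl)acetate is silylated (TBSCl, imidazole) to methyl {4-[(tert-butyldimethylsilyl)oxy]phenyl}acetate F11 and brominated through its enolate (LiN(SiMe3)2, THF, −78 °C, then CBr4) to racemic methyl bromo{4-[(tert-butyldimethylsilyl)oxy]phenyl}acetate F12. Evans alkylation of the sodium (Z)-enolate of F10 (NaN(SiMe3)2, THF, −78 °C) with F12 takes place anti to the benzyl group of the auxiliary and fixes the (R) configuration of the benzyl-bearing carbon. The alkylation does not control the aryl-bearing carbon, so the wanted diastereomer, methyl (2S,3R)-4-[(4S)-4-benzyl-2-oxo-1,3-oxazolidin-3-yl]-2-{4-[(tert-butyldimethylsilyl)oxy]phenyl}-3-({4-[(tert-butyldimethylsilyl)oxy]-3-(3-methylbut-2-en-1-yl)phenyl}methyl)-4-oxobutanoate F13, is separated from its epimer at that carbon, which is recycled by DBU equilibration. LiOH/H2O2 (THF/H2O, 0 °C) cleaves the auxiliary while sparing the methyl ester and gives (2R,3S)-2-({4-[(tert-butyldimethylsilyl)oxy]-3-(3-methylbut-2-en-1-yl)phenyl}methyl)-3-{4-[(tert-butyldimethylsilyl)oxy]phenyl}-4-methoxy-4-oxobutanoic acid F14. Bu4NF/AcOH (THF, 0 °C) removes both silyl groups to give 14.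

**Further compounds**
F1 | step 2 | 4-[(tert-butyldimethylsilyl)oxy]-3-(3-methylbut-2-en-1-yl)benzaldehyde | CC(C)=CCc1cc(C=O)ccc1O[Si](C)(C)C(C)(C)C
F2 | step 2 | {4-[(tert-butyldimethylsilyl)oxy]-3-(3-methylbut-2-en-1-yl)phenyl}methanol | CC(C)=CCc1cc(CO)ccc1O[Si](C)(C)C(C)(C)C
F3 | step 2 | tert-butyl[4-(chloromethyl)-2-(3-methylbut-2-en-1-yl)phenoxy]dimethylsilane | CC(C)=CCc1cc(CCl)ccc1O[Si](C)(C)C(C)(C)C
F4 | step 2 | tert-butyldimethyl{2-(3-methylbut-2-en-1-yl)-4-[(4,4,5,5-tetramethyl-1,3,2-dioxaborolan-2-yl)methyl]phenoxy}silane | CC(C)=CCc1cc(CB2OC(C)(C)C(C)(C)O2)ccc1O[Si](C)(C)C(C)(C)C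
F5 | step 4 | 4-hydroxy-3-{[4-hydroxy-3-(3-methylbut-2-en-1-yl)phenyl]methyl}furan-2(5H)-one | O=C1OCC(O)=C1Cc1ccc(O)c(CC=C(C)C)c1
F6 | step 4 | 4-{[4-hydroxy-3-(3-methylbut-2-en-1-yl)phenyl]methyl}-5-oxo-2,5-dihydrofuran-3-yl 4-methylbenzenesulfonate | Cc1ccc(cc1)S(=O)(=O)OC1=C(Cc2ccc(O)c(CC=C(C)C)c2)C(=O)OC1
F7 | step 4 | 4-(4-hydroxyphenyl)-3-{[4-hydroxy-3-(3-methylbut-2-en-1-yl)phenyl]methyl}furan-2(5H)-one | O=C1OCC(c2ccc(O)cc2)=C1Cc1ccc(O)c(CC=C(C)C)c1
F8 | step 4 | 5-hydroperoxy-4-(4-hydroxyphenyl)-3-{[4-hydroxy-3-(3-methylbut-2-en-1-yl)phenyl]methyl}furan-2(5H)-one (racemic) | O=C1OC(OO)C(c2ccc(O)cc2)=C1Cc1ccc(O)c(CC=C(C)C)c1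
F9 | step 5 | (4S)-4-benzyl-3-[(2E)-3-{4-[(tert-butyldimethylsilyl)oxy]-3-(3-methylbut-2-en-1-yl)phenyl}prop-2-enoyl]-1,3-oxazolidin-2-one | O=C(/C=C/c1ccc(O[Si](C)(C)C(C)(C)C)c(CC=C(C)C)c1)N1[C@@H](Cc2ccccc2)COC1=O
F10 | step 5 | (4S)-4-benzyl-3-(3-{4-[(tert-butyldimethylsilyl)oxy]-3-(3-methylbut-2-en-1-yl)phenyl}propanoyl)-1,3-oxazolidin-2-one | O=C(CCc1ccc(O[Si](C)(C)C(C)(C)C)c(CC=C(C)C)c1)N1[C@@H](Cc2ccccc2)COC1=O
F11 | step 5 | methyl {4-[(tert-butyldimethylsilyl)oxy]phenyl}acetate | COC(=O)Cc1ccc(O[Si](C)(C)C(C)(C)C)cc1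
F12 | step 5 | methyl bromo{4-[(tert-butyldimethylsilyl)oxy]phenyl}acetate (racemic) | COC(=O)C(Br)c1ccc(O[Si](C)(C)C(C)(C)C)cc1
F13 | step 5 | methyl (2S,3R)-4-[(4S)-4-benzyl-2-oxo-1,3-oxazolidin-3-yl]-2-{4-[(tert-butyldimethylsilyl)oxy]phenyl}-3-({4-[(tert-butyldimethylsilyl)oxy]-3-(3-methylbut-2-en-1-yl)phenyl}methyl)-4-oxobutanoate | COC(=O)[C@H](c1ccc(O[Si](C)(C)C(C)(C)C)cc1)[C@@H](Cc1ccc(O[Si](C)(C)C(C)(C)C)c(CC=C(C)C)c1)C(=O)N1[C@@H](Cc2ccccc2)COC1=O
F14 | step 5 | (2R,3S)-2-({4-[(tert-butyldimethylsilyl)oxy]-3-(3-methylbut-2-en-1-yl)phenyl}methyl)-3-{4-[(tert-butyldimethylsilyl)oxy]phenyl}-4-methoxy-4-oxobutanoic acid | COC(=O)[C@H](c1ccc(O[Si](C)(C)C(C)(C)C)cc1)[C@@H](Cc1ccc(O[Si](C)(C)C(C)(C)C)c(CC=C(C)C)c1)C(=O)O
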